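**Retrosynthetic overview**
1. Chain: acid 21 ⇐ ester hydrolysis ⇐ Wittig at C-11/C-12 between a ring-bearing C15 phosphonium salt and a C12 aldehyde ester (from the commercial C10 trienedial); the C15 unit ⇐ Wittig at C-7/C-8 of ring aldehyde 10 with a C5 ester ylide.
2. Ring aldehyde 10 ⇐ hydride cleavage and re-oxidation of a spiro-dioxolanone. Its pivalaldehyde acetal ring is temporary (not in the target, formed in step 1): it ties O-6 to C-7 and relays chirality from (S)-2-hydroxy-3-methylbutanoic acid.
3. Key disconnection: the C-1/C-2 and C-5/C-6 bonds of the cyclohexane (the only ring of the target, formed in step 3) are cut together, to 1-methylcyclobutan-1-ol and an isopropylidene dioxolanone. Strain-release ring opening, radical addition and aldol return make both bonds.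
4. Enabling feature: the cyclohexane carries a ditertiary trans-1,2-diol next to the gem-dimethyl carbon. C-5 (C(OH)CH3) with CH2-4, CH2-3 and CH2-2 is the skeleton of 1-methylcyclobutanol; C-1/C-6/C-7 is the β,β-dimethyl-α-oxyacrylate skeleton of α-hydroxyisovaleric acid. The C-5/C-6 diol bond is therefore an enolate-to-ketone aldol bond and C-1 is the β-carbon of a radical acceptor.

Key step: step 3

Remark: the SMILES is read as the (5R,6R) trans-diol with an all-E chain (azafrin); carotenoid locants are used (C-1 = CMe2, C-2 to C-4 = ring CH2, C-5 = C(OH)CH3, C-6 = C(OH) bearing the chain, C-7 onward = chain), and 11 and 17 are taken as the commercial E isomers.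

**Route**

Step 1
Reactants: 1 (2S)-2-hydroxy-3-methylbutanoic acid; 2 2,2-dimethylpropanal (pivalaldehyde)
Product: 3 (2S,5S)-2-tert-butyl-5-(propan-2-yl)-1,3-dioxolan-4-one (cis)
Conditions: TsOH·H2O (5 mol %), pentane, reflux, Dean–Stark trap; crystallisation
Reagents that add atoms: none
Why: Acid-catalysed acetalisation with water removal is under thermodynamic control and should give mainly the cis dioxolanone, the new acetal carbon being set by the existing stereocentre of 1 (tert-butyl and isopropyl on the same face).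

Step 2
Reactants: 3 (2S,5S)-2-tert-butyl-5-(propan-2-yl)-1,3-dioxolan-4-one
Product: 5 (2S)-2-tert-butyl-5-(propan-2-ylidene)-1,3-dioxolan-4-one, via tertiary bromide 4 (not isolated)
Conditions: NBS (1.1 equiv), AIBN (5 mol %), PhCF3, 85 °C; then Et3N (1.5 equiv), 0 °C to rt
Reagents that add atoms: none
Why: Wohl–Ziegler radical bromination should take the captodative ring C–H, and E2 loss of HBr can only use the isopropyl methine hydrogen, so the tetrasubstituted alkene forms while the acetal stereocentre stays untouched.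

Step 3
Reactants: 5 (2S)-2-tert-butyl-5-(propan-2-ylidene)-1,3-dioxolan-4-one; 6 1-methylcyclobutan-1-ol
Product: 8 (2S,5R,6R)-2-tert-butyl-6-hydroxy-6,10,10-trimethyl-1,3-dioxaspiro[4.5]decan-4-one, via cerium enolate 7 (not isolated)
Conditions: 6 (3 equiv), CeCl3 (10 mol %), Bu4NCl (20 mol %), 9,10-diphenylanthracene (10 mol %), MeCN, 400 nm LEDs, 25 °C, argon
Reagents that add atoms: none
Why: Proposed new method: CeCl3 and 6 form, after oxidation by photoexcited 9,10-diphenylanthracene, a tetravalent cerium alkoxide whose ligand-to-metal charge-transfer homolysis gives the alkoxy radical; strain-release β-scission of the cyclobutane delivers the 4-oxopentyl radical, which adds to the exocyclic isopropylidene carbon of 5 (forming the C-1/C-2 bond and a captodative ring radical), the diphenylanthracene radical anion reduces this radical to cerium enolate 7, and 7 adds to its own methyl ketone (forming the C-5/C-6 bond) before proton transfer from 6 closes the cycle. The closest known reaction type is the cerium-photocatalysed formal cycloaddition (ring opening, Giese addition, aldol return) of cycloalkanols with electron-poor alkenes, together with the known radical additions to 5-methylene-1,3-dioxolan-4-ones; untested is the fully substituted alkene terminus. The cyclohexane, the only ring closed, forms by a 6-(enolexo)-exo-trig aldol addition favoured by the gem-dimethyl group. The spiro carbon (C-6) is controlled by the tert-butyl group of the temporary acetal, which shields one face of the planar enolate so that the ketone bonds anti to it (net retention of the hydroxy-acid configuration), and the carbinol carbon (C-5) by a chair-like transition state in which trivalent cerium bridges enolate and ketone oxygens and the ketone methyl sits equatorial, away from the axial methyl on C-1, which places the new hydroxyl cis to the lactone carbonyl and trans to the acetal oxygen. The step needs regioselective radical attack at the isopropylidene carbon, radical addition faster than hydrogen abstraction and ring closure faster than enolate protonation; the captodative stabilisation of the adduct radical, the polarity match of a nucleophilic alkyl radical with a Lewis-acid-bound acceptor, the excess of 6 and the tethered unhindered methyl ketone are meant to secure these.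

Step 4
Reactants: 8 (2S,5R,6R)-2-tert-butyl-6-hydroxy-6,10,10-trimethyl-1,3-dioxaspiro[4.5]decan-4-one
Product: 9 (1S,2R)-1-(hydroxymethyl)-2,6,6-trimethylcyclohexane-1,2-diol
Conditions: LiAlH4 (3 equiv), THF, −20 to 0 °C (inverse addition); aq. potassium sodium tartrate
Reagents that add atoms: none
Why: Hydride reduction of the acylal-type lactone should open the temporary dioxolanone faster than the aldolate can reopen, the released pivalaldehyde being reduced to neopentyl alcohol and no stereocentre being touched.

Step 5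
Reactants: 9 (1S,2R)-1-(hydroxymethyl)-2,6,6-trimethylcyclohexane-1,2-diol
Product: 10 (1R,2R)-1,2-dihydroxy-2,6,6-trimethylcyclohexane-1-carbaldehyde
Conditions: (COCl)2 (1.3 equiv), DMSO, CH2Cl2, −78 °C; Et3N, −78 to −20 °C; used at once
Reagents that add atoms: none
Why: Swern oxidation can only oxidise the primary alcohol because the two tertiary alcohols carry no carbinol hydrogen, and the cold non-aqueous conditions should spare the β-hydroxy aldehyde from retro-aldol opening.

Step 6
Reactants: 11 ethyl (2E)-4-bromo-3-methylbut-2-enoate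
Product: 12 [(2E)-4-ethoxy-2-methyl-4-oxobut-2-en-1-yl]triphenylphosphonium bromide
Conditions: PPh3 (1.05 equiv), toluene, rt to 40 °C; filtration
Reagents that add atoms: triphenylphosphine, c1ccc(cc1)P(c1ccccc1)c1ccccc1
Why: SN2 quaternisation of triphenylphosphine by the primary allylic bromide should give the crystalline C5 Wittig salt.

Step 7
Reactants: 10 (1R,2R)-1,2-dihydroxy-2,6,6-trimethylcyclohexane-1-carbaldehyde; 12 [(2E)-4-ethoxy-2-methyl-4-oxobut-2-en-1-yl]triphenylphosphonium bromide
Product: 13 ethyl (2E,4E)-5-[(1R,2R)-1,2-dihydroxy-2,6,6-trimethylcyclohexyl]-3-methylpenta-2,4-dienoate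
Conditions: 12 (1.5 equiv), 1,2-epoxybutane (solvent), 80 °C, sealed tube; chromatography
Reagents that add atoms: none
Why: Wittig olefination with the ester-stabilised vinylogous ylide, generated without added base by bromide opening of the epoxide, should give the E alkene at C-7/C-8 and keep the base-sensitive β-hydroxy aldehyde intact, any 9Z isomer being removable by chromatography.

Step 8
Reactants: 13 ethyl (2E,4E)-5-[(1R,2R)-1,2-dihydroxy-2,6,6-trimethylcyclohexyl]-3-methylpenta-2,4-dienoate
Product: 14 (1R,2R)-1-[(1E,3E)-5-hydroxy-3-methylpenta-1,3-dien-1-yl]-2,6,6-trimethylcyclohexane-1,2-diol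
Conditions: iBu2AlH (4.5 equiv), CH2Cl2, −78 to 0 °C; aq. potassium sodium tartrate
Reagents that add atoms: none
Why: 1,2-Reduction of the dienoate by the aluminium hydride should give the allylic alcohol without touching the diene, the two free hydroxyls only consuming extra hydride.

Step 9
Reactants: 14 (1R,2R)-1-[(1E,3E)-5-hydroxy-3-methylpenta-1,3-dien-1-yl]-2,6,6-trimethylcyclohexane-1,2-diol
Product: 16 [(2E,4E)-5-[(1R,2R)-1,2-dihydroxy-2,6,6-trimethylcyclohexyl]-3-methylpenta-2,4-dien-1-yl]triphenylphosphonium bromide, via allylic bromide 15 (not isolated)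
Conditions: CBr4 (1.2 equiv), PPh3 (2.5 equiv), 2,6-lutidine (0.2 equiv), CH2Cl2/MeCN, −20 °C to rt
Reagents that add atoms: triphenylphosphine, c1ccc(cc1)P(c1ccccc1)c1ccccc1; carbon tetrabromide, BrC(Br)(Br)Br
Why: Appel bromination should convert only the unhindered primary allylic alcohol by SN2 attack on its oxyphosphonium ion without acid, and the excess phosphine then quaternises the bromide in the same flask to the C15 Wittig salt.

Step 10
Reactants: 17 (2E,4E,6E)-2,7-dimethylocta-2,4,6-trienedial; 18 ethyl (triphenylphosphoranylidene)acetate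
Product: 19 ethyl (2E,4E,6E,8E)-4,9-dimethyl-10-oxodeca-2,4,6,8-tetraenoate
Conditions: 18 (1.0 equiv) added slowly, CH2Cl2, 0 °C to rt; chromatography
Reagents that add atoms: none
Why: Wittig reaction of the stabilised ylide with one of the two equivalent aldehyde groups is E-selective, and slow addition of one equivalent should limit double olefination because the first olefination makes the remaining aldehyde less electrophilic.

Step 11
Reactants: 16 [(2E,4E)-5-[(1R,2R)-1,2-dihydroxy-2,6,6-trimethylcyclohexyl]-3-methylpenta-2,4-dien-1-yl]triphenylphosphonium bromide; 19 ethyl (2E,4E,6E,8E)-4,9-dimethyl-10-oxodeca-2,4,6,8-tetraenoate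
Product: 20 ethyl (2E,4E,6E,8E,10E,12E,14E)-15-[(1R,2R)-1,2-dihydroxy-2,6,6-trimethylcyclohexyl]-4,9,13-trimethylpentadeca-2,4,6,8,10,12,14-heptaenoate
Conditions: 1,2-epoxybutane/EtOH, 80 °C, dark; then heptane, reflux, dark (Z to E equilibration)
Reagents that add atoms: none
Why: Wittig coupling of the C15 ylide with the polyenal builds the C-11/C-12 alkene under base-free conditions, and thermal equilibration should convert the sterically hindered 11Z isomer into the all-E chain.

Step 12
Reactants: 20 ethyl ester of the target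
Product: 21 (2E,4E,6E,8E,10E,12E,14E)-15-[(1R,2R)-1,2-dihydroxy-2,6,6-trimethylcyclohexyl]-4,9,13-trimethylpentadeca-2,4,6,8,10,12,14-heptaenoic acid (azafrin)
Conditions: LiOH·H2O (5 equiv), THF/EtOH/H2O, 25 °C, dark, argon; then AcOH to pH 5
Reagents that add atoms: lithium hydroxide, [Li+].[OH-]
Why: Saponification of the conjugated ethyl ester at room temperature followed by weak-acid neutralisation should free the acid without ionising the tertiary allylic alcohol or isomerising the polyene.

**Compound list**
1 | (2S)-2-hydroxy-3-methylbutanoic acid | CC(C)[C@H](O)C(=O)O | starting material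
2 | 2,2-dimethylpropanal (pivalaldehyde) | CC(C)(C)C=O | starting material
3 | (2S,5S)-2-tert-butyl-5-(propan-2-yl)-1,3-dioxolan-4-one | O=C1O[C@@H](C(C)(C)C)O[C@H]1C(C)C | intermediate
4 | (2R,5R)-5-bromo-2-tert-butyl-5-(propan-2-yl)-1,3-dioxolan-4-one (bromine drawn trans to tert-butyl; either epimer eliminates to 5) | O=C1O[C@@H](C(C)(C)C)O[C@@]1(Br)C(C)C | intermediate
5 | (2S)-2-tert-butyl-5-(propan-2-ylidene)-1,3-dioxolan-4-one | O=C1O[C@@H](C(C)(C)C)OC1=C(C)C | intermediate
6 | 1-methylcyclobutan-1-ol | CC1(O)CCC1 | starting material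
7 | (2S)-2-tert-butyl-5-(2-methyl-6-oxoheptan-2-yl)-2H-1,3-dioxol-4-olate (cerium-bound enolate) | CC(=O)CCCC(C)(C)C1=C([O-])O[C@@H](C(C)(C)C)O1 | intermediate
8 | (2S,5R,6R)-2-tert-butyl-6-hydroxy-6,10,10-trimethyl-1,3-dioxaspiro[4.5]decan-4-one | O=C1O[C@@H](C(C)(C)C)O[C@@]12C(C)(C)CCC[C@@]2(C)O | intermediate
9 | (1S,2R)-1-(hydroxymethyl)-2,6,6-trimethylcyclohexane-1,2-diol | OC[C@@]1(O)C(C)(C)CCC[C@@]1(C)O | intermediate
10 | (1R,2R)-1,2-dihydroxy-2,6,6-trimethylcyclohexane-1-carbaldehyde | O=C[C@@]1(O)C(C)(C)CCC[C@@]1(C)O | intermediate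
11 | ethyl (2E)-4-bromo-3-methylbut-2-enoate | CCOC(=O)/C=C(C)/CBr | starting material
12 | [(2E)-4-ethoxy-2-methyl-4-oxobut-2-en-1-yl]triphenylphosphonium bromide | CCOC(=O)/C=C(C)/C[P+](c1ccccc1)(c1ccccc1)c1ccccc1.[Br-] | intermediate
13 | ethyl (2E,4E)-5-[(1R,2R)-1,2-dihydroxy-2,6,6-trimethylcyclohexyl]-3-methylpenta-2,4-dienoate | CCOC(=O)/C=C(C)/C=C/[C@@]1(O)C(C)(C)CCC[C@@]1(C)O | intermediate
14 | (1R,2R)-1-[(1E,3E)-5-hydroxy-3-methylpenta-1,3-dien-1-yl]-2,6,6-trimethylcyclohexane-1,2-diol | OC/C=C(C)/C=C/[C@@]1(O)C(C)(C)CCC[C@@]1(C)O | intermediate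
15 | (1R,2R)-1-[(1E,3E)-5-bromo-3-methylpenta-1,3-dien-1-yl]-2,6,6-trimethylcyclohexane-1,2-diol | BrC/C=C(C)/C=C/[C@@]1(O)C(C)(C)CCC[C@@]1(C)O | intermediate
16 | [(2E,4E)-5-[(1R,2R)-1,2-dihydroxy-2,6,6-trimethylcyclohexyl]-3-methylpenta-2,4-dien-1-yl]triphenylphosphonium bromide | [Br-].c1ccccc1[P+](c1ccccc1)(c1ccccc1)C/C=C(C)/C=C/[C@@]1(O)C(C)(C)CCC[C@@]1(C)O | intermediate
17 | (2E,4E,6E)-2,7-dimethylocta-2,4,6-trienedial | CC(/C=O)=C\C=C\C=C(C)\C=O | starting material
18 | ethyl (triphenylphosphoranylidene)acetate | CCOC(=O)C=P(c1ccccc1)(c1ccccc1)c1ccccc1 | starting material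
19 | ethyl (2E,4E,6E,8E)-4,9-dimethyl-10-oxodeca-2,4,6,8-tetraenoate | CC(/C=O)=C\C=C\C=C(C)\C=C\C(=O)OCC | intermediate
20 | ethyl (2E,4E,6E,8E,10E,12E,14E)-15-[(1R,2R)-1,2-dihydroxy-2,6,6-trimethylcyclohexyl]-4,9,13-trimethylpentadeca-2,4,6,8,10,12,14-heptaenoate | CC(/C=C/C=C(C)/C=C/[C@@]1(O)C(C)(C)CCC[C@@]1(C)O)=C\C=C\C=C(C)\C=C\C(=O)OCC | intermediate
21 | (2E,4E,6E,8E,10E,12E,14E)-15-[(1R,2R)-1,2-dihydroxy-2,6,6-trimethylcyclohexyl]-4,9,13-trimethylpentadeca-2,4,6,8,10,12,14-heptaenoic acid, (5R,6R)-5,6-dihydroxy-5,6-dihydro-10'-apo-β-caroten-10'-oic acid | CC(/C=C/C=C(C)/C=C/[C@@]1(O)C(C)(C)CCC[C@@]1(C)O)=C\C=C\C=C(C)\C=C\C(=O)O | target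

**Step count**
Total: 12 steps. Longest linear sequence: 10 steps (1, 2, 3, 4, 5, 7, 8, 9, 11, 12); steps 6 and 10 are side branches.

**Steps most likely to fail**

1. Step 3 (proposed new method). The primary 4-oxopentyl radical may add too slowly to the fully substituted alkene carbon of 5 and be lost by hydrogen abstraction. Enolate 7 may also be protonated, or the aldolate may reopen by retro-aldol, before the ring is secured. The fallback is stepwise polar chemistry of known types; it sets out from 5 and comes back at 8. Conjugate addition to 5 of the organocopper reagent made from pent-4-en-1-ylmagnesium bromide, CuI and BF3·OEt2 (THF, −78 to −30 °C), with protonation anti to tert-butyl, gives (2S,5S)-2-tert-butyl-5-(2-methylhept-6-en-2-yl)-1,3-dioxolan-4-one F1. Tsuji–Wacker oxidation (PdCl2, CuCl, O2, DMF/H2O) gives the methyl ketone (2S,5S)-2-tert-butyl-5-(2-methyl-6-oxoheptan-2-yl)-1,3-dioxolan-4-one F2. Radical bromination as in step 2 (NBS, AIBN) gives the tertiary bromide (2R,5R)-5-bromo-2-tert-butyl-5-(2-methyl-6-oxoheptan-2-yl)-1,3-dioxolan-4-one F3. SmI2 (THF, −78 °C) then closes the ring by an intramolecular samarium Reformatsky addition, through the same metal-bridged, anti-to-tert-butyl arrangement, to give 8.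

2. Step 9. Activation of the dienyl alcohol may lead to ionisation or allylic transposition across the diene, loss of the tertiary allylic C-6 hydroxyl, or attack of the ring hydroxyls on the activated dienyl system. The fallback reverses the polarity of the coupling so that the diol fragment is never an electrophile; it sets out from 14 (and uses 19) and comes back at 20. MnO2 (CH2Cl2, rt) oxidises 14 to (2E,4E)-5-[(1R,2R)-1,2-dihydroxy-2,6,6-trimethylcyclohexyl]-3-methylpenta-2,4-dienal F4. NaBH4 (EtOH, 0 °C) reduces only the aldehyde of 19 to ethyl (2E,4E,6E,8E)-10-hydroxy-4,9-dimethyldeca-2,4,6,8-tetraenoate F5. PPh3·HBr (MeOH, rt) converts F5, which has no acid-sensitive group, into [(2E,4E,6E,8E)-10-ethoxy-2,7-dimethyl-10-oxodeca-2,4,6,8-tetraen-1-yl]triphenylphosphonium bromide F6. Wittig coupling of F4 with F6 in 1,2-epoxybutane, followed by the thermal equilibration of step 11, gives 20.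

3. Step 7. The hindered, neopentyl-type aldehyde 10 may react too slowly, so that retro-aldol opening of the β-hydroxy aldehyde or scrambling of the C-9/C-10 geometry through the allylic ylide takes over. The fallback replaces olefination by cross-coupling; it sets out from 10 and comes back at 13. Takai iodo-olefination (CrCl2, CHI3, THF, 0 °C, non-basic, E-selective) gives (1R,2R)-1-[(E)-2-iodoethenyl]-2,6,6-trimethylcyclohexane-1,2-diol F7. Stille coupling of F7 with ethyl (2E)-3-(tributylstannyl)but-2-enoate (Pd2(dba)3, AsPh3, CuI, DMF, 40 °C) gives 13 with both alkene geometries retained.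

**Further compounds**
F1 | step 3 | (2S,5S)-2-tert-butyl-5-(2-methylhept-6-en-2-yl)-1,3-dioxolan-4-one | O=C1O[C@@H](C(C)(C)C)O[C@H]1C(C)(C)CCCC=C
F2 | step 3 | (2S,5S)-2-tert-butyl-5-(2-methyl-6-oxoheptan-2-yl)-1,3-dioxolan-4-one | O=C1O[C@@H](C(C)(C)C)O[C@H]1C(C)(C)CCCC(C)=O
F3 | step 3 | (2R,5R)-5-bromo-2-tert-butyl-5-(2-methyl-6-oxoheptan-2-yl)-1,3-dioxolan-4-one | O=C1O[C@@H](C(C)(C)C)O[C@@]1(Br)C(C)(C)CCCC(C)=O
F4 | step 9 | (2E,4E)-5-[(1R,2R)-1,2-dihydroxy-2,6,6-trimethylcyclohexyl]-3-methylpenta-2,4-dienal | O=C/C=C(C)/C=C/[C@@]1(O)C(C)(C)CCC[C@@]1(C)O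
F5 | step 9 | ethyl (2E,4E,6E,8E)-10-hydroxy-4,9-dimethyldeca-2,4,6,8-tetraenoate | CC(/CO)=C\C=C\C=C(C)\C=C\C(=O)OCC
F6 | step 9 | [(2E,4E,6E,8E)-10-ethoxy-2,7-dimethyl-10-oxodeca-2,4,6,8-tetraen-1-yl]triphenylphosphonium bromide | CC(/C[P+](c1ccccc1)(c1ccccc1)c1ccccc1)=C\C=C\C=C(C)\C=C\C(=O)OCC.[Br-]
F7 | step 7 | (1R,2R)-1-[(E)-2-iodoethenyl]-2,6,6-trimethylcyclohexane-1,2-diol | I/C=C/[C@@]1(O)C(C)(C)CCC[C@@]1(C)O
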